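## Structural features

The target is a 2-aryl-2,3-dihydrobenzofuran (benzofuran numbering O1, C2, C3, C3a, C4–C7, C7a is used for every intermediate, open-chain ones included; the cyclohexene is numbered as in shikimic acid). Ring A is fused to the dihydrofuran ring through C3a and C7a and carries an (E)-acrylic acid at C4 and a phenol at C7. C2 bears a 3,4-dihydroxyphenyl group (ring B), and C3 bears a carboxyl group esterified by O5 of (−)-shikimic acid, whose O3, O4 and carboxyl group are free. C2 and C3 are adjacent stereocentres, (2S,3R), with aryl and ester cis; the three contiguous shikimate stereocentres are insulated from them by the ester link and come from the chiral pool. The cis ester is the less stable epimer and C3–H is both benzylic and alpha to the ester, so any base able to enolise it leads into the trans series. Further fragile points are the benzylic C2–O1 aryl ether para to a ring-B oxygen (ionisable in strong acid), the shikimate ester beside a vicinal diol (acyl migration), the oxidisable catechol and phenol, and the crowded 1,2,3,4-tetrasubstituted ring A. The real difficulty is to reach the kinetic cis-(2S,3R) arrangement with the shikimate ester already in place and to keep it to the end. The feature used is that O1 is an aryl ether oxygen on C7a, which lies between the oxygen-bearing C7 and C3a: O1–C7a can be made last, from an open-chain anti hydroxy ester in which C2 and C3 are already fixed, by a reaction that breaks no bond at either stereocentre.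

## Logic of the disconnections

21 ⇒ 20. No skeletal bond is cut, only the C–O bonds of two tert-butyl esters, one methoxymethyl ether and two isopropylidene ketals. All five fall to acid, so one operation frees seven acidic groups that would otherwise interfere with enolate and palladium chemistry. The demand is an acid strong enough for the ring-B ketal that neither ionises C2–O1 nor moves the acyl group on the shikimate triol.

20 ⇒ 19. The acrylate C=C is cut. This keeps a Michael acceptor away from the enolate, hydride and palladium steps and reduces the C4 substituent to one carbon. The forward olefination must be E-selective on a hindered aldehyde and too weakly basic to touch C3–H.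

19 ⇒ 18. The aldehyde is traced back to its dioxolane, because a free aldehyde cannot coexist with a zinc enolate, a lithium enolate or a hydride-transfer catalyst. The forward hydrolysis has to spare the aliphatic ketal, the MOM ether and the tert-butyl ester.

18 ⇒ 17. The O1–C7a bond is cut. The bicyclic core becomes an acyclic anti beta-hydroxy ester with an aryl triflate, the ring closure creates no stereocentre, and neither bond to C2 or C3 is broken. The stereochemical bookkeeping was checked: anti in the chain (carbinol S, alpha carbon R) corresponds to cis-(2S,3R) in the ring. The forward C–O coupling must be faster than epimerisation at C3, retro-aldol cleavage, beta-hydride elimination and loss of the triflyl group.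

17 ⇒ 16. The C2–H bond is cut, which returns both stereocentres to one stereolabile alpha-aryl beta-keto ester. The forward reduction must choose one carbonyl face and, through equilibration of the alpha centre, the epimer that leads to anti.

16 ⇒ 11 + 14. The C2–C3 bond is cut between the acyl carbon and the enolate carbon. The route becomes convergent, with ring B arriving as an acid chloride. The forward step needs C- over O-acylation and a base that spares the triflate and the shikimate.

11 ⇒ 5 + 9. The C3–C3a bond is cut between ring A and an acetate enolate. The shikimate is delivered as part of the nucleophile, so no esterification is ever carried out on a hindered or epimerisable acid. The forward coupling must take place at C–Br beside an untouched C–OTf, between two ortho substituents.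

5 ⇒ 4 ⇒ 3 ⇒ 2 ⇒ 1. Only functional groups on ring A change: the acetal, MOM in place of methyl, and the triflate. Two points of the ring-A design needed correction. A methyl ether on the C7 oxygen could not be removed at the end under conditions the ester and the cis centre survive, so it is exchanged for MOM at the start. A free C7a phenol beside the arylacetate would lactonise to a benzofuran-2-one with loss of the shikimate, so the triflate is installed first and carried through. Sulfonylating the C7a oxygen while the C7 oxygen is still methylated also removes any regiochemical choice between the two oxygens. Compound 17 itself is kept as drawn.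

9 ⇒ 8 ⇒ 7 ⇒ 6. The O5–acyl bond, the tert-butyl ester and the ketal are removed in turn. The cis 3,4-diol is the only pair that can form a five-membered ketal, which leaves O5 as the single free hydroxyl. The forward esterification of the acid must not alkylate that hydroxyl.

14 ⇒ 13 ⇒ 12. The acyl chloride and the catechol ketal are removed. The forward ketalisation of an electron-poor catechol needs removal of methanol.

## Other disconnections considered

Alternative 1: The cut is C7–C7a of ring A, at the oxidation level of an aromatic benzofuran. In the forward sense the pentenoic acid A2 (furyl and carboxymethyl cis on the double bond) would be heated with Ac2O/NaOAc. The mixed anhydride should give a dienylketene that undergoes 6π-electrocyclisation onto the free furan alpha carbon; tautomerisation and acetylation should then give the 7-acetoxybenzofuran A1.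
- In its favour: ring A is built with the C4 and C7 substituents placed by the connectivity of the chain, so the substitution pattern of a tetrasubstituted arene is not an issue. No precious metal or hindered cross-coupling is needed, and the thermal pericyclic step is robust.
- Against it here: A1 is flat at C2 and C3, so both stereocentres remain to be made by a cis-selective, enantioselective reduction of a tetrasubstituted, electron-poor furan double bond. The ethyl ester must then be exchanged for the shikimate at the stage of the cis acid, with hydrolysis and carboxyl activation at the most labile centre. If the shikimate is attached before the reduction, its own alkene competes.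
- Comparison: on the reliability of the key step itself and on the construction of ring A, the alternative is the better. The chosen plan buys ring A ready-made and spends its key step on a ring closure that cannot disturb the stereocentres. After A1 a reduction, an ester exchange, the change of CH2OAc to the acrylate and the deprotections remain, against three operations after 18, so on stereochemical security and step economy the chosen plan is ahead.

Alternative 2: The cuts are C3a–C7a and C6–C7 of ring A, with the furan oxygen becoming the C7 phenol. In the forward sense the furan–yne A4, an ethynyl ether on O1, would be treated with a cationic monovalent gold complex such as (Ph3P)AuNTf2. Furan C2 should attack the oxygen-bearing alkyne carbon (5-exo), and the cyclopropyl carbenoid, ring-opened carbonyl ylide, oxepine and arene oxide should lead to the phenol A3.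
- In its favour: one neutral, room-temperature step forms ring A, the dihydrofuran ring and the C7 phenol. C2 and C3 are set in an open chain, and C3 is at the alcohol oxidation level, so it cannot epimerise during ring formation. On this point the alternative is better than the chosen plan, whose ring closure is run on an enolisable ester.
- Against it here: the C3 carboxyl must afterwards be raised through the cis aldehyde, which epimerises even more readily than the ester, and then esterified late with a hindered secondary alcohol. The ethynyl ether of a secondary benzylic alcohol needs strong base to prepare and is thermally fragile. The free furan C5 position and two primary silyl ethers that must be told apart add further uncertainty.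
- Comparison: in bonds and rings formed per step the alternative is superior. Mechanistically it rests on a multi-stage gold cascade with an unusual ynol ether substrate, against a single reductive elimination. In overall step economy it is behind, because two oxidations, the esterification, a second oxidation and the olefination all follow the key step.

Alternative 3: The cut is C2–C3. In the forward sense the shikimate aryldiazoacetate A6 would be decomposed by a chiral divalent rhodium carboxylate dimer such as Rh2(PTTL)4 or Rh2(DOSP)4, of the handedness that leads to the (2S,3R) product. The carbenoid at C3 should insert into the benzylic C–H bond next to the ether oxygen (1,5-insertion), forming C2–C3, the ring and both stereocentres, to give A5.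
- In its favour: the shikimate ester and the acrylate are already in place, only a deprotection follows, no base is present at the ring closure, and cis products are the usual kinetic outcome of such insertions. On step economy and on the absence of base the alternative is better than the chosen plan.
- Against it here: both stereocentres arise in the ring-forming event under a chiral catalyst that has to match or override the chiral ester. The carbenoid carbon sits between two ortho substituents, which twists the donor aryl group out of conjugation and should lower rate and selectivity. Insertion into the shikimate C4–H bond alpha to oxygen, cyclopropanation of two alkenes and oxonium ylide formation at O1 compete, and the diazo transfer has to be done on a hindered arylacetate.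
- Comparison: the chosen plan separates stereocontrol (reduction of 16, checked on open-chain 17) from ring closure (a C–O coupling that breaks no bond at C2 or C3), so the two can be optimised and verified independently. The price is more steps and a basic ring closure. The alternative is shorter and more elegant but stakes both stereocentres, the chemoselectivity and the ring on one step.

Key step: step 13

## Steps

Step 1
Reactants: 1 2-bromo-3-hydroxy-4-methoxybenzaldehyde
Product: 2 2-bromo-3-formyl-6-methoxyphenyl trifluoromethanesulfonate
Conditions: Tf2O, pyridine, CH2Cl2, 0 °C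
Reagents that add atoms: trifluoromethanesulfonic anhydride, O=S(=O)(OS(=O)(=O)C(F)(F)F)C(F)(F)F
Why: O-sulfonylation of the only free phenol; it places the future leaving group on the C7a oxygen while the C7 oxygen is still a methyl ether, so the two ring-A oxygens never have to be distinguished.

Step 2
Reactants: 2 2-bromo-3-formyl-6-methoxyphenyl trifluoromethanesulfonate
Product: 3 2-bromo-3-formyl-6-hydroxyphenyl trifluoromethanesulfonate
Conditions: BBr3, CH2Cl2, –78 °C → rt; aqueous work-up
Reagents that add atoms: none
Why: Lewis-acid demethylation of an aryl methyl ether; aryl triflate, aryl bromide and (after hydrolytic work-up) the aldehyde are inert to BBr3, and the methyl group has to go now because it could not be removed at the end.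

Step 3
Reactants: 3 2-bromo-3-formyl-6-hydroxyphenyl trifluoromethanesulfonate
Product: 4 2-bromo-3-formyl-6-(methoxymethoxy)phenyl trifluoromethanesulfonate
Conditions: MOMCl, iPr2NEt, CH2Cl2, 0 °C → rt
Reagents that add atoms: chloromethyl methyl ether, COCCl
Why: Williamson-type O-alkylation of the acidic para-formyl phenol; MOM survives enolates, hydride transfer and palladium and falls in the final acid step. The para-formyl phenoxide is the more stable anion and is alkylated quickly under a weak amine base, so migration of the triflyl group to the neighbouring oxygen should not intervene.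

Step 4
Reactants: 4 2-bromo-3-formyl-6-(methoxymethoxy)phenyl trifluoromethanesulfonate
Product: 5 2-bromo-3-(1,3-dioxolan-2-yl)-6-(methoxymethoxy)phenyl trifluoromethanesulfonate
Conditions: TMSOCH2CH2OTMS, TMSOTf (2 mol %), CH2Cl2, –78 → –20 °C; pyridine quench
Reagents that add atoms: 1,2-bis(trimethylsilyloxy)ethane, C[Si](C)(C)OCCO[Si](C)(C)C
Why: Noyori acetalisation under aprotic conditions masks the aldehyde against the zinc enolate, the lithium enolate and the hydride transfer to come, without the protic acid and heat that would endanger the MOM ether.

Step 5
Reactants: 6 (−)-shikimic acid, (3R,4S,5R)-3,4,5-trihydroxycyclohex-1-ene-1-carboxylic acid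
Product: 7 3,4-O-isopropylidene-(−)-shikimic acid (cis-fused ketal on O3 and O4, free 5-OH, free acid)
Conditions: 2-methoxypropene, CSA (cat.), acetone, 0 °C → rt
Reagents that add atoms: 2-methoxypropene, COC(C)=C
Why: Acid-catalysed ketalisation; only the cis 3,4-diol can span a five-membered dioxolane on the cyclohexene, so the trans-disposed 5-OH stays free. No stereocentre is touched.

Step 6
Reactants: 7 3,4-O-isopropylidene-(−)-shikimic acid
Product: 8 tert-butyl 3,4-O-isopropylidene-(−)-shikimate (free 5-OH)
Conditions: tert-butyl 2,2,2-trichloroacetimidate, CH2Cl2/cyclohexane, rt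
Reagents that add atoms: tert-butyl 2,2,2-trichloroacetimidate, CC(C)(C)OC(=N)C(Cl)(Cl)Cl
Why: Imidate esterification: the carboxylic acid protonates the imidate and captures the tert-butyl cation; without an added Lewis acid the secondary alcohol is not alkylated and the ketal is not endangered.

Step 7
Reactants: 8 tert-butyl 3,4-O-isopropylidene-(−)-shikimate
Product: 9 tert-butyl 5-O-(bromoacetyl)-3,4-O-isopropylidene-(−)-shikimate
Conditions: BrCH2COBr, pyridine, CH2Cl2, –20 → 0 °C
Reagents that add atoms: bromoacetyl bromide, BrCC(Br)=O
Why: O-acylation of the secondary alcohol with an acid bromide; the C5–O bond is not broken, so the configuration is retained, and the alpha-bromo ester is ready for zinc insertion.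

Step 8
Reactants: 5 2-bromo-3-(1,3-dioxolan-2-yl)-6-(methoxymethoxy)phenyl trifluoromethanesulfonate; 9 tert-butyl 5-O-(bromoacetyl)-3,4-O-isopropylidene-(−)-shikimate
Product: 11 tert-butyl 5-O-{[6-(1,3-dioxolan-2-yl)-3-(methoxymethoxy)-2-(trifluoromethanesulfonyloxy)phenyl]acetyl}-3,4-O-isopropylidene-(−)-shikimate, via bromozinc enolate 10 (not isolated)
Conditions: 9, Zn (TMSCl-activated), THF, rt; then 5, Pd(dba)2 (5 mol %), P(tBu)3 (6 mol %), THF, rt → 45 °C
Reagents that add atoms: none
Why: Reformatsky reagent formation followed by Pd-catalysed alpha-arylation of a zinc ester enolate (Negishi-like). Zerovalent palladium carrying P(tBu)3 inserts into C–Br in preference to C–OTf, and the neutral zinc enolate tolerates the esters, ketal, acetal and triflate. Delivering the shikimate through the nucleophile removes any later esterification.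

Step 9
Reactants: 12 3,4-dihydroxybenzoic acid
Product: 13 2,2-dimethyl-1,3-benzodioxole-5-carboxylic acid
Conditions: Me2C(OMe)2, TsOH·H2O (cat.), toluene, reflux, MeOH removed over 4 Å sieves
Reagents that add atoms: 2,2-dimethoxypropane, COC(C)(C)OC
Why: Acid-catalysed transketalisation of the catechol, driven by removal of methanol; the isopropylidene group withstands base, enolates and palladium and is cleaved by the final acid.

Step 10
Reactants: 13 2,2-dimethyl-1,3-benzodioxole-5-carboxylic acid
Product: 14 2,2-dimethyl-1,3-benzodioxole-5-carbonyl chloride
Conditions: (COCl)2, DMF (cat.), CH2Cl2, 0 °C → rt; evaporated and used crude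
Reagents that add atoms: oxalyl chloride, ClC(=O)C(Cl)=O
Why: Acid chloride formation through the Vilsmeier-type chloroiminium intermediate; the aryl ketal tolerates the brief exposure to HCl.

Step 11
Reactants: 11 tert-butyl 5-O-{[6-(1,3-dioxolan-2-yl)-3-(methoxymethoxy)-2-(trifluoromethanesulfonyloxy)phenyl]acetyl}-3,4-O-isopropylidene-(−)-shikimate; 14 2,2-dimethyl-1,3-benzodioxole-5-carbonyl chloride
Product: 16 tert-butyl 5-O-{2-[6-(1,3-dioxolan-2-yl)-3-(methoxymethoxy)-2-(trifluoromethanesulfonyloxy)phenyl]-3-(2,2-dimethyl-1,3-benzodioxol-5-yl)-3-oxopropanoyl}-3,4-O-isopropylidene-(−)-shikimate (interconverting epimers at the alpha carbon), via lithium enolate 15 (not isolated)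
Conditions: LiN(SiMe3)2 (2.1 equiv), THF, –78 °C; then 14, –78 → –40 °C; AcOH quench
Reagents that add atoms: none
Why: Crossed Claisen C-acylation of an ester enolate with an acid chloride; the second equivalent of the hindered amide base takes up the more acidic product, so it cannot quench unreacted enolate. The alpha centre formed is stereolabile and is deliberately left uncontrolled.

Step 12
Reactants: 16 the alpha-aryl beta-keto ester
Product: 17 tert-butyl 5-O-{(2R,3S)-2-[6-(1,3-dioxolan-2-yl)-3-(methoxymethoxy)-2-(trifluoromethanesulfonyloxy)phenyl]-3-(2,2-dimethyl-1,3-benzodioxol-5-yl)-3-hydroxypropanoyl}-3,4-O-isopropylidene-(−)-shikimate (anti; in benzofuran numbering carbinol C2 is S and alpha carbon C3 is R)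
Conditions: RuCl[(S,S)-TsDPEN](p-cymene) (3 mol %), HCO2H/Et3N (5:2), DMF, 30 °C
Reagents that add atoms: none
Why: Noyori–Ikariya asymmetric transfer hydrogenation with dynamic kinetic resolution. The (S,S) catalyst delivers hydride to the aryl ketone face that gives the S carbinol (the usual aryl/alkyl rule). The alpha centre equilibrates through the enol under Et3N faster than reduction, and the epimer reduced is expected to be the one with the ester antiperiplanar to the incoming hydride (polar Felkin–Anh), which gives the anti product.

Step 13
Reactants: 17 the anti beta-hydroxy ester with the C7a triflate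
Product: 18 tert-butyl 5-O-{[(2S,3R)-2-(2,2-dimethyl-1,3-benzodioxol-5-yl)-4-(1,3-dioxolan-2-yl)-7-(methoxymethoxy)-2,3-dihydro-1-benzofuran-3-yl]carbonyl}-3,4-O-isopropylidene-(−)-shikimate (cis)
Conditions: Pd(OAc)2 (5 mol %), 2-(di-tert-butylphosphino)-1,1'-binaphthyl (7.5 mol %), K3PO4 (2 equiv, anhydrous, ground), 4 Å sieves, toluene, 70 °C
Reagents that add atoms: none
Why: Intramolecular Buchwald–Hartwig C–O cross-coupling: zerovalent palladium, formed in situ from Pd(OAc)2 and the phosphine, adds oxidatively into the C7a–OTf bond. The C2 hydroxyl then binds to the cationic divalent palladium centre and is deprotonated there by the insoluble phosphate, giving a six-membered aryl(alkoxo)palladacycle. C–O reductive elimination, accelerated by the bulky di-tert-butyl biaryl phosphine, forms O1–C7a and returns zerovalent palladium. The closest known reaction type is the palladium-catalysed cyclisation of 2-(2-haloaryl)ethanols bearing secondary carbinols to 2-substituted dihydrobenzofurans. The five-membered dihydrofuran ring closes in the exo sense (5-exo at the arene carbon: the bond that breaks at C7a lies outside the new ring) by reductive elimination from the six-membered palladacycle. No stereocentre is created: the C2–O bond is never broken, so C2 stays S, C3 is not involved, and the anti relationship of the chain is transcribed into the cis ring. The selectivity needed is that coupling outruns epimerisation at C3, retro-aldol cleavage, beta-hydride elimination from the palladium alkoxide and loss or transfer of the triflyl group. A weak heterogeneous base in a non-polar solvent keeps free alkoxide and enolate negligible, the twisted, doubly ortho-substituted ring A makes C3–H poorly acidic, the short tether makes alkoxide capture intramolecular, and the bulky ligand favours reductive elimination over beta-hydride elimination.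

Step 14
Reactants: 18 the cis dihydrobenzofuran with the C4 dioxolane
Product: 19 tert-butyl 5-O-{[(2S,3R)-2-(2,2-dimethyl-1,3-benzodioxol-5-yl)-4-formyl-7-(methoxymethoxy)-2,3-dihydro-1-benzofuran-3-yl]carbonyl}-3,4-O-isopropylidene-(−)-shikimate
Conditions: PPTS (0.2 equiv), acetone/H2O (20:1), 50 °C
Reagents that add atoms: water, O
Why: Acid-catalysed acetal hydrolysis; in acetone the two isopropylidene ketals can only exchange with the solvent and so persist, whereas the dioxolane is lost irreversibly. PPTS is too weak for the MOM ether and the tert-butyl ester, and no base is present to touch C3.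

Step 15
Reactants: 19 the C4 aldehyde
Product: 20 tert-butyl 5-O-{[(2S,3R)-4-[(E)-3-tert-butoxy-3-oxoprop-1-enyl]-2-(2,2-dimethyl-1,3-benzodioxol-5-yl)-7-(methoxymethoxy)-2,3-dihydro-1-benzofuran-3-yl]carbonyl}-3,4-O-isopropylidene-(−)-shikimate
Conditions: Ph3P=CHCO2tBu (1.5 equiv), toluene, 50 °C
Reagents that add atoms: tert-butyl (triphenylphosphoranylidene)acetate, CC(C)(C)OC(=O)C=P(c1ccccc1)(c1ccccc1)c1ccccc1
Why: Wittig olefination with a stabilised ylide, which is E-selective through the reversible, thermodynamically controlled oxaphosphetane and far too weakly basic to enolise the C3 ester. The tert-butyl ester matches the other acid-labile groups.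

Step 16
Reactants: 20 the fully protected acrylate
Product: 21 5-O-{[(2S,3R)-4-[(E)-2-carboxyethenyl]-2-(3,4-dihydroxyphenyl)-7-hydroxy-2,3-dihydro-1-benzofuran-3-yl]carbonyl}-(−)-shikimic acid (target)
Conditions: TFA/H2O (9:1), 0 °C → rt; evaporation below rt, reversed-phase chromatography
Reagents that add atoms: none
Why: Acidic global deprotection: acidolysis of both tert-butyl esters (loss of isobutene) and hydrolysis of the MOM ether and both isopropylidene ketals in one operation. The absence of base preserves C3, and the electron-withdrawing ester on C3 together with low temperature and short exposure is meant to keep the benzylic C2–O1 bond from ionising.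

## Compound list

1 | 2-bromo-3-hydroxy-4-methoxybenzaldehyde | COc1ccc(C=O)c(Br)c1O | starting material
2 | 2-bromo-3-formyl-6-methoxyphenyl trifluoromethanesulfonate | COc1ccc(C=O)c(Br)c1OS(=O)(=O)C(F)(F)F | intermediate
3 | 2-bromo-3-formyl-6-hydroxyphenyl trifluoromethanesulfonate | Oc1ccc(C=O)c(Br)c1OS(=O)(=O)C(F)(F)F | intermediate
4 | 2-bromo-3-formyl-6-(methoxymethoxy)phenyl trifluoromethanesulfonate | COCOc1ccc(C=O)c(Br)c1OS(=O)(=O)C(F)(F)F | intermediate
5 | 2-bromo-3-(1,3-dioxolan-2-yl)-6-(methoxymethoxy)phenyl trifluoromethanesulfonate | COCOc1ccc(C2OCCO2)c(Br)c1OS(=O)(=O)C(F)(F)F | intermediate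
6 | (−)-shikimic acid | O[C@@H]1CC(C(=O)O)=C[C@@H](O)[C@H]1O | starting material
7 | 3,4-O-isopropylidene-(−)-shikimic acid | O[C@@H]1CC(C(=O)O)=C[C@H]2OC(C)(C)O[C@H]21 | intermediate
8 | tert-butyl 3,4-O-isopropylidene-(−)-shikimate | O[C@@H]1CC(C(=O)OC(C)(C)C)=C[C@H]2OC(C)(C)O[C@H]21 | intermediate
9 | tert-butyl 5-O-(bromoacetyl)-3,4-O-isopropylidene-(−)-shikimate | BrCC(=O)O[C@@H]1CC(C(=O)OC(C)(C)C)=C[C@H]2OC(C)(C)O[C@H]21 | intermediate
10 | bromozinc enolate (Reformatsky reagent) of 9, not isolated | Br[Zn]CC(=O)O[C@@H]1CC(C(=O)OC(C)(C)C)=C[C@H]2OC(C)(C)O[C@H]21 | intermediate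
11 | tert-butyl 5-O-{[6-(1,3-dioxolan-2-yl)-3-(methoxymethoxy)-2-(trifluoromethanesulfonyloxy)phenyl]acetyl}-3,4-O-isopropylidene-(−)-shikimate | O1CCOC1c1ccc(OCOC)c(OS(=O)(=O)C(F)(F)F)c1CC(=O)O[C@@H]1CC(C(=O)OC(C)(C)C)=C[C@H]2OC(C)(C)O[C@H]21 | intermediate
12 | 3,4-dihydroxybenzoic acid | OC(=O)c1ccc(O)c(O)c1 | starting material
13 | 2,2-dimethyl-1,3-benzodioxole-5-carboxylic acid | OC(=O)c1ccc2OC(C)(C)Oc2c1 | intermediate
14 | 2,2-dimethyl-1,3-benzodioxole-5-carbonyl chloride | ClC(=O)c1ccc2OC(C)(C)Oc2c1 | intermediate
15 | lithium enolate of 11, not isolated | O1CCOC1c1ccc(OCOC)c(OS(=O)(=O)C(F)(F)F)c1C=C(O[Li])O[C@@H]1CC(C(=O)OC(C)(C)C)=C[C@H]2OC(C)(C)O[C@H]21 | intermediate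
16 | alpha-aryl beta-keto ester, epimers at the alpha carbon | O1CCOC1c1ccc(OCOC)c(OS(=O)(=O)C(F)(F)F)c1C(C(=O)O[C@@H]1CC(C(=O)OC(C)(C)C)=C[C@H]2OC(C)(C)O[C@H]21)C(=O)c1ccc2OC(C)(C)Oc2c1 | intermediate
17 | anti beta-hydroxy ester with the C7a triflate (carbinol S, alpha carbon R) | O1CCOC1c1ccc(OCOC)c(OS(=O)(=O)C(F)(F)F)c1[C@@H](C(=O)O[C@@H]1CC(C(=O)OC(C)(C)C)=C[C@H]2OC(C)(C)O[C@H]21)[C@H](O)c1ccc2OC(C)(C)Oc2c1 | intermediate
18 | cis-(2S,3R) dihydrobenzofuran shikimate ester with the C4 dioxolane | O1CCOC1c1ccc(OCOC)c2c1[C@@H](C(=O)O[C@@H]1CC(C(=O)OC(C)(C)C)=C[C@H]3OC(C)(C)O[C@H]31)[C@@H](c1ccc3OC(C)(C)Oc3c1)O2 | intermediate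
19 | cis-(2S,3R) dihydrobenzofuran shikimate ester with the C4 aldehyde | O=Cc1ccc(OCOC)c2c1[C@@H](C(=O)O[C@@H]1CC(C(=O)OC(C)(C)C)=C[C@H]3OC(C)(C)O[C@H]31)[C@@H](c1ccc3OC(C)(C)Oc3c1)O2 | intermediate
20 | fully protected target with the (E)-tert-butyl acrylate at C4 | CC(C)(C)OC(=O)/C=C/c1ccc(OCOC)c2c1[C@@H](C(=O)O[C@@H]1CC(C(=O)OC(C)(C)C)=C[C@H]3OC(C)(C)O[C@H]31)[C@@H](c1ccc3OC(C)(C)Oc3c1)O2 | intermediate
21 | 5-O-{[(2S,3R)-4-[(E)-2-carboxyethenyl]-2-(3,4-dihydroxyphenyl)-7-hydroxy-2,3-dihydro-1-benzofuran-3-yl]carbonyl}-(−)-shikimic acid | O=C(O)/C=C/c1ccc(O)c2c1[C@@H](C(=O)O[C@@H]1CC(C(=O)O)=C[C@@H](O)[C@H]1O)[C@@H](c1ccc(O)c(O)c1)O2 | target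

## Step count and least certain steps

Total: 16 steps. Longest linear sequence: 11 steps (steps 1, 2, 3, 4, 8, 11, 12, 13, 14, 15, 16, from 1 to 21). The shikimate branch (steps 5–7) and the aroyl branch (steps 9–10) join at steps 8 and 11.

Step 13 (key step). Oxidative addition into a triflate flanked by two ortho substituents may be slow. That would leave time for base-mediated loss of the triflyl group (including its transfer to the C2 alkoxide), for beta-hydride elimination from the palladium alkoxide with reduction of the arene, or for enolisation at C3. As a fallback, 17 would be converted by Miyaura borylation of the triflate (PdCl2(dppf), bis(pinacolato)diboron, KOAc, dioxane, 80 °C) into the arylboronic pinacol ester F1. The same O1–C7a bond would then be closed oxidatively by Chan–Lam etherification (Cu(OAc)2, pyridine, 4 Å sieves, CH2Cl2, air, room temperature), which needs neither heat nor an inorganic base, and the route is rejoined at 18.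

Step 8. Insertion into the hindered C–Br bond may be slow enough for the neighbouring triflate to compete, or the zinc enolate may be consumed by protonation before transmetalation. As a fallback, 5 would undergo Stille coupling with allyltributylstannane (Pd(PPh3)4, toluene, 90 °C, no chloride additive, so that the bromide reacts) to give the allylarene F2. Lemieux–Johnson cleavage (OsO4 cat., NaIO4, 2,6-lutidine, dioxane/H2O) would give the arylacetaldehyde F3, and Pinnick oxidation (NaClO2, NaH2PO4, 2-methyl-2-butene, tBuOH/H2O) the arylacetic acid F4. Carbodiimide esterification of F4 with alcohol 8 (EDC·HCl, DMAP, CH2Cl2) returns to 11 and makes 9 and 10 unnecessary.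

Step 11. The crowded enolate may be acylated on oxygen or twice, and enolate or amide base may attack the sulfur of the neighbouring triflate. As a fallback, acid chloride 14 would be reduced with LiAlH(OtBu)3 (THF, –78 °C) to 2,2-dimethyl-1,3-benzodioxole-5-carbaldehyde F5. Enolate 15, made with one equivalent of LiN(SiMe3)2, would add to F5 to give the beta-hydroxy ester as a mixture of diastereomers F6, and Dess–Martin periodinane (NaHCO3, CH2Cl2) would oxidise F6 to 16.

Step 12. The reduction may prefer the alpha epimer in which the bulky ring A, not the ester, lies anti to the incoming hydride, which leads to the syn series and so to the trans ring. The chiral ester may also be mismatched with the catalyst, or the hindered ketone may react sluggishly. As a fallback that bypasses 16, ester 11 would be enolised with dicyclohexylboron triflate and Et3N (CH2Cl2, –78 °C) to the boron enolate F7, in which aryl and the boron-bound oxygen are trans. Addition to aldehyde F5 (made from 14 as in the fallback to step 11) through a chair transition state should give the anti aldols. Because of the shikimate unit the two anti products are diastereomers, so 17 would be separated by chromatography from the anti diastereomer F8 (carbinol R, alpha carbon S), and the route resumes at 17.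

Step 16. The ring-B ketal needs strong acid, and prolonged exposure invites heterolysis of the benzylic C2–O1 bond with loss of the cis relationship, acyl migration on the shikimate triol, and capture of tert-butyl or methoxymethyl cations by the liberated catechol, or its addition to the cinnamic acid. As a fallback the last two operations would be reversed. Aldehyde 19 would be deprotected first (TFA/H2O 9:1, 0 °C), when only one tert-butyl cation is released and no acrylate is present, to give the unprotected 4-formyl triol acid F9. The acrylic acid would then be formed on the unprotected compound by Knoevenagel–Doebner condensation with malonic acid (pyridine, beta-alanine, 50 °C), which gives 21 directly.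

## Further compounds

F1 | step 13 | arylboronic pinacol ester corresponding to 17 (Bpin at C7a in place of the triflate) | O1CCOC1c1ccc(OCOC)c(B2OC(C)(C)C(C)(C)O2)c1[C@@H](C(=O)O[C@@H]1CC(C(=O)OC(C)(C)C)=C[C@H]2OC(C)(C)O[C@H]21)[C@H](O)c1ccc2OC(C)(C)Oc2c1
F2 | step 8 | 2-allyl-3-(1,3-dioxolan-2-yl)-6-(methoxymethoxy)phenyl trifluoromethanesulfonate | C=CCc1c(C2OCCO2)ccc(OCOC)c1OS(=O)(=O)C(F)(F)F
F3 | step 8 | 2-[6-(1,3-dioxolan-2-yl)-3-(methoxymethoxy)-2-(trifluoromethanesulfonyloxy)phenyl]acetaldehyde | O=CCc1c(C2OCCO2)ccc(OCOC)c1OS(=O)(=O)C(F)(F)F
F4 | step 8 | 2-[6-(1,3-dioxolan-2-yl)-3-(methoxymethoxy)-2-(trifluoromethanesulfonyloxy)phenyl]acetic acid | OC(=O)Cc1c(C2OCCO2)ccc(OCOC)c1OS(=O)(=O)C(F)(F)F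
F5 | step 11 | 2,2-dimethyl-1,3-benzodioxole-5-carbaldehyde | O=Cc1ccc2OC(C)(C)Oc2c1
F6 | step 11 | beta-hydroxy ester from 15 and F5, mixture of diastereomers at the carbinol and alpha carbons | O1CCOC1c1ccc(OCOC)c(OS(=O)(=O)C(F)(F)F)c1C(C(=O)O[C@@H]1CC(C(=O)OC(C)(C)C)=C[C@H]2OC(C)(C)O[C@H]21)C(O)c1ccc2OC(C)(C)Oc2c1
F7 | step 12 | dicyclohexylboron enolate of 11, aryl trans to the boron-bound oxygen, not isolated | O1CCOC1c1ccc(OCOC)c(OS(=O)(=O)C(F)(F)F)c1/C=C(/OB(C1CCCCC1)C1CCCCC1)O[C@@H]1CC(C(=O)OC(C)(C)C)=C[C@H]2OC(C)(C)O[C@H]21
F8 | step 12 | anti diastereomer of 17 (carbinol R, alpha carbon S) | O1CCOC1c1ccc(OCOC)c(OS(=O)(=O)C(F)(F)F)c1[C@H](C(=O)O[C@@H]1CC(C(=O)OC(C)(C)C)=C[C@H]2OC(C)(C)O[C@H]21)[C@@H](O)c1ccc2OC(C)(C)Oc2c1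
F9 | step 16 | 5-O-{[(2S,3R)-2-(3,4-dihydroxyphenyl)-4-formyl-7-hydroxy-2,3-dihydro-1-benzofuran-3-yl]carbonyl}-(−)-shikimic acid | O=Cc1ccc(O)c2c1[C@@H](C(=O)O[C@@H]1CC(C(=O)O)=C[C@@H](O)[C@H]1O)[C@@H](c1ccc(O)c(O)c1)O2
A1 | alternative 1 | ethyl 7-acetoxy-4-(acetoxymethyl)-2-(2,2-dimethyl-1,3-benzodioxol-5-yl)-1-benzofuran-3-carboxylate | CC(=O)OCc1ccc(OC(C)=O)c2oc(-c3ccc4OC(C)(C)Oc4c3)c(C(=O)OCC)c12
A2 | alternative 1 | (3E)-5-acetoxy-4-[5-(2,2-dimethyl-1,3-benzodioxol-5-yl)-4-(ethoxycarbonyl)furan-3-yl]pent-3-enoic acid (furyl and carboxymethyl cis) | OC(=O)C/C=C(\c1coc(-c2ccc3OC(C)(C)Oc3c2)c1C(=O)OCC)COC(C)=O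
A3 | alternative 2 | cis 7-hydroxy-2,3-dihydrobenzofuran with a triisopropylsilyloxymethyl group at C3 and a tert-butyldimethylsilyloxymethyl group at C4, (2S,3S) by the sequence rule, same spatial arrangement as the target | CC(C)(C)[Si](C)(C)OCc1ccc(O)c2c1[C@@H](CO[Si](C(C)C)(C(C)C)C(C)C)[C@@H](c1ccc3OC(C)(C)Oc3c1)O2
A4 | alternative 2 | ethynyl ether of the 1-aryl-2-[3-(tert-butyldimethylsilyloxymethyl)furan-2-yl]-3-(triisopropylsilyloxy)propan-1-ol, configured as in A3 | CC(C)(C)[Si](C)(C)OCc1ccoc1[C@@H](CO[Si](C(C)C)(C(C)C)C(C)C)[C@@H](c1ccc2OC(C)(C)Oc2c1)OC#C
A5 | alternative 3 | protected target with a tert-butyldimethylsilyl ether at C7, cis-(2S,3R) | CC(C)(C)OC(=O)/C=C/c1ccc(O[Si](C)(C)C(C)(C)C)c2c1[C@@H](C(=O)O[C@@H]1CC(C(=O)OC(C)(C)C)=C[C@H]3OC(C)(C)O[C@H]31)[C@@H](c1ccc3OC(C)(C)Oc3c1)O2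
A6 | alternative 3 | shikimate aryldiazoacetate with the ortho (2,2-dimethyl-1,3-benzodioxol-5-yl)methoxy group | CC(C)(C)OC(=O)/C=C/c1ccc(O[Si](C)(C)C(C)(C)C)c(OCc2ccc3OC(C)(C)Oc3c2)c1C(=[N+]=[N-])C(=O)O[C@@H]1CC(C(=O)OC(C)(C)C)=C[C@H]2OC(C)(C)O[C@H]21
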